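**Plan**

- Side-chain carbons are counted C1' (ring-bound CH2) to C16'. The retrosynthesis cuts: the quinone oxygens (back to a 2,5-dimethoxy-3-methylphenyl ring); the sp3–sp2 bond C5'–C6'; the C7' methyl and C6' iodide (back to a terminal alkyne); the C11'–CH2OH bond and C10'–H (back to a C10'≡C11' alkyne); C11'–C12' (acetylide plus Weinreb amide); aryl–C1' (arylcopper plus geranyl bromide).
- Forward: the C6'–C16' half is built as an (E)-vinyl iodide carrying the free allylic 1,3-diol. The C1'–C5' half is built as the N-acyloxyphthalimide of the one-carbon-longer acid, obtained by excising the terminal isopropylidene of a geranyl arene. The two halves are joined, and the arene is oxidised to the quinone last.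
- Stereochemistry: C12' (R) from Noyori asymmetric transfer hydrogenation of an ynone; C10'=C11' from hydroxyl-directed trans-hydrostannation followed by carbonylation with retention; C6'=C7' (E) from syn-methylalumination and iodinolysis; C2'=C3' (E) from geranyl bromide.
- Enabling feature: C5' is a primary sp3 carbon insulated from C2'=C3' by C4' (homoallylic, not allylic), and C6' is the CH end of a 2-methylalk-1-enyl unit. Both can therefore be made electrophilic (active ester losing CO2; vinyl iodide) and joined by nickel-catalysed reductive coupling of two like-polarity carbons, with the free diol unprotected.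

Key step: step 17

Assumption: hexa-1,5-diyne, 4-methylpent-3-enoic acid, 4-methoxy-2-methylphenol and geranyl bromide are taken as commercial; the quinone is carried as its hydroquinone dimethyl ether because it would not survive organolithium, hydride or reductive nickel conditions.

**Route**

Step 1
Reactants: 1 hexa-1,5-diyne
Product: 3 trimethyl(hexa-1,5-diyn-1-yl)silane, via lithium hexa-1,5-diyn-1-ide 2 (not isolated)
Conditions: 1 (3 equiv), n-BuLi (1.0 equiv), THF, −78 °C; Me3SiCl (1.0 equiv), −78 °C → rt; distillation, excess 1 recovered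
Reagents that add atoms: chlorotrimethylsilane C[Si](C)(C)Cl
Why: Mono-deprotonation of the symmetrical diyne used in excess and C-silylation of the acetylide should mask one alkyne terminus until step 8 and leave the other free for step 3.

Step 2
Reactants: 4 4-methylpent-3-enoic acid
Product: 5 N-methoxy-N,4-dimethylpent-3-enamide
Conditions: MeNH(OMe)·HCl, EDC·HCl, HOBt, N-methylmorpholine, CH2Cl2, 0 °C → rt
Reagents that add atoms: N,O-dimethylhydroxylamine hydrochloride CNOC.Cl
Why: Carbodiimide amidation should give the Weinreb amide under near-neutral conditions that give the trisubstituted β,γ-alkene no reason to move into conjugation.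

Step 3
Reactants: 3 trimethyl(hexa-1,5-diyn-1-yl)silane; 5 N-methoxy-N,4-dimethylpent-3-enamide
Product: 7 2-methyl-11-(trimethylsilyl)undec-2-ene-6,10-diyn-5-one, via lithium 6-(trimethylsilyl)hexa-1,5-diyn-1-ide 6 (not isolated)
Conditions: 3, n-BuLi, THF, −78 °C; 5, −78 → 0 °C; inverse quench into cold aq. NaHSO4
Reagents that add atoms: none
Why: Weinreb ketone synthesis: the chelated tetrahedral adduct should stop at single addition, and the acidic inverse quench protonates the released amine before it can add to the ynone.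

Step 4
Reactants: 7 2-methyl-11-(trimethylsilyl)undec-2-ene-6,10-diyn-5-one
Product: 8 (5R)-2-methyl-11-(trimethylsilyl)undec-2-ene-6,10-diyn-5-ol
Conditions: Ru[(R,R)-TsNCHPhCHPhNH](p-cymene) (preformed amido complex, 1 mol %), i-PrOH, rt
Reagents that add atoms: none
Why: Noyori asymmetric transfer hydrogenation of an α,β-acetylenic ketone, in which the alkynyl group is the π-directing substituent, so the (R,R)-catalyst should deliver hydride to the face giving the (R)-carbinol; base-free conditions spare the doubly activated CH2.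

Step 5
Reactants: 8 (5R)-2-methyl-11-(trimethylsilyl)undec-2-ene-6,10-diyn-5-ol
Product: 9 (5R,6Z)-2-methyl-6-(tributylstannyl)-11-(trimethylsilyl)undeca-2,6-dien-10-yn-5-ol
Conditions: Bu3SnH (1.05 equiv, slow addition), [Cp*RuCl]4 (1.5 mol %), CH2Cl2, rt
Reagents that add atoms: tributyltin hydride CCCC[SnH](CCCC)CCCC
Why: Hydroxyl-directed ruthenium-catalysed trans-hydrostannation should place tin on the alkyne carbon next to the carbinol and hydrogen anti to it, fixing the C10'=C11' geometry; the silyl-capped alkyne lacks the directing hydroxyl and should react more slowly.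

Step 6
Reactants: 9 (5R,6Z)-2-methyl-6-(tributylstannyl)-11-(trimethylsilyl)undeca-2,6-dien-10-yn-5-ol
Product: 10 methyl (2Z)-2-[(1R)-1-hydroxy-4-methylpent-3-en-1-yl]-7-(trimethylsilyl)hept-2-en-6-ynoate
Conditions: CO (1 atm), MeOH, Pd(OAc)2 (5 mol %), Ph3As (10 mol %), 1,4-benzoquinone (1.5 equiv), CF3CO2H (1.0 equiv), rt
Reagents that add atoms: carbon monoxide [C-]#[O+]; methanol CO
Why: Hydroxyl-assisted oxidative methoxycarbonylation of an alkenylstannane (Stille-type transmetalation to divalent palladium, CO insertion, methanolysis, reoxidation of zerovalent palladium by benzoquinone) should replace tin by CO2Me with retention of alkene geometry.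

Step 7
Reactants: 10 methyl (2Z)-2-[(1R)-1-hydroxy-4-methylpent-3-en-1-yl]-7-(trimethylsilyl)hept-2-en-6-ynoate
Product: 11 (5R,6E)-6-(hydroxymethyl)-2-methyl-11-(trimethylsilyl)undeca-2,6-dien-10-yn-5-ol
Conditions: i-Bu2AlH (3.5 equiv), CH2Cl2, −78 → −20 °C; aq. potassium sodium tartrate (KNaC4H4O6)
Reagents that add atoms: none
Why: 1,2-Reduction of the enoate by the aluminium hydride should give the allylic primary alcohol without touching the silylalkyne or the alkenes.

Step 8
Reactants: 11 (5R,6E)-6-(hydroxymethyl)-2-methyl-11-(trimethylsilyl)undeca-2,6-dien-10-yn-5-ol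
Product: 12 (5R,6E)-6-(hydroxymethyl)-2-methylundeca-2,6-dien-10-yn-5-ol
Conditions: K2CO3 (0.3 equiv), MeOH, rt
Reagents that add atoms: none
Why: Base-catalysed methanolysis of the C–Si bond of a silylalkyne should free the terminal alkyne.

Step 9
Reactants: 12 (5R,6E)-6-(hydroxymethyl)-2-methylundeca-2,6-dien-10-yn-5-ol
Product: 14 (5R,6E,10E)-6-(hydroxymethyl)-11-iodo-2,10-dimethylundeca-2,6,10-trien-5-ol, via bis(dimethylaluminium) alkoxide of the (E)-alkenyldimethylalane 13 (not isolated)
Conditions: Me3Al (5 equiv), Cp2ZrCl2 (0.5 equiv), CH2Cl2, 0 °C → rt; I2 (1.5 equiv), THF, −30 → 0 °C; aq. KNaC4H4O6/Na2S2O3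
Reagents that add atoms: trimethylaluminium C[Al](C)C; iodine II
Why: Negishi zirconium-catalysed carboalumination adds methyl and aluminium syn across the terminal alkyne with aluminium at the terminal carbon, and iodinolysis with retention should give the (E)-2-methylvinyl iodide, the two hydroxyls being carried as aluminium alkoxides.

Step 10
Reactants: 15 4-methoxy-2-methylphenol
Product: 16 2-bromo-4-methoxy-6-methylphenol
Conditions: Br2 (1.0 equiv), CH2Cl2, 0 °C
Reagents that add atoms: bromine BrBr
Why: Electrophilic aromatic bromination should go to the only free position ortho to the hydroxyl, the strongest director, since the para position is blocked.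

Step 11
Reactants: 16 2-bromo-4-methoxy-6-methylphenol
Product: 17 1-bromo-2,5-dimethoxy-3-methylbenzene
Conditions: MeI, K2CO3, acetone, reflux
Reagents that add atoms: iodomethane CI
Why: Williamson O-methylation of the phenoxide should give the hydroquinone dimethyl ether that masks the quinone.

Step 12
Reactants: 17 1-bromo-2,5-dimethoxy-3-methylbenzene; 18 geranyl bromide [(2E)-1-bromo-3,7-dimethylocta-2,6-diene]
Product: 21 1-[(2E)-3,7-dimethylocta-2,6-dien-1-yl]-2,5-dimethoxy-3-methylbenzene, via (2,5-dimethoxy-3-methylphenyl)lithium 19 (not isolated), via (2,5-dimethoxy-3-methylphenyl)copper 20 (not isolated)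
Conditions: n-BuLi, THF, −78 °C; CuBr·SMe2 (1.0 equiv), −78 → −40 °C; 18, −78 → 0 °C
Reagents that add atoms: none
Why: Bromine–lithium exchange, transmetalation to copper and SN2 allylation of the arylcopper should join ring and chain at C1' with the E geometry of C2'=C3' taken unchanged from geranyl bromide.

Step 13
Reactants: 21 1-[(2E)-3,7-dimethylocta-2,6-dien-1-yl]-2,5-dimethoxy-3-methylbenzene
Product: 23 3-[(3E)-5-(2,5-dimethoxy-3-methylphenyl)-3-methylpent-3-en-1-yl]-2,2-dimethyloxirane (racemic at the oxirane carbon), via (6E)-3-bromo-8-(2,5-dimethoxy-3-methylphenyl)-2,6-dimethyloct-6-en-2-ol 22 (not isolated)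
Conditions: NBS (1.05 equiv), THF/H2O, 0 °C; then K2CO3, MeOH, rt
Reagents that add atoms: water O; N-bromosuccinimide O=C1CCC(=O)N1Br (its bromine is carried only by 22)
Why: Bromohydrin formation in aqueous medium should favour the exposed terminal isopropylidene over the inner alkene, and base closes the bromohydrin to the terminal epoxide.

Step 14
Reactants: 23 3-[(3E)-5-(2,5-dimethoxy-3-methylphenyl)-3-methylpent-3-en-1-yl]-2,2-dimethyloxirane
Product: 24 (4E)-6-(2,5-dimethoxy-3-methylphenyl)-4-methylhex-4-enal
Conditions: H5IO6 (1.2 equiv), THF/H2O, 0 °C → rt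
Reagents that add atoms: none
Why: Periodic acid should hydrolyse the epoxide and cleave the resulting glycol in one operation, excising the isopropylidene carbons as acetone.

Step 15
Reactants: 24 (4E)-6-(2,5-dimethoxy-3-methylphenyl)-4-methylhex-4-enal
Product: 25 (4E)-6-(2,5-dimethoxy-3-methylphenyl)-4-methylhex-4-enoic acid
Conditions: NaClO2, NaH2PO4, 2-methyl-2-butene, t-BuOH/H2O, 0 °C → rt
Reagents that add atoms: sodium chlorite [Na+].[O-]Cl=O
Why: Pinnick oxidation should convert the aldehyde into the acid while the alkene scavenger removes hypochlorous acid before it can chlorinate the electron-rich ring or the alkene.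

Step 16
Reactants: 25 (4E)-6-(2,5-dimethoxy-3-methylphenyl)-4-methylhex-4-enoic acid
Product: 26 1,3-dioxo-1,3-dihydro-2H-isoindol-2-yl (4E)-6-(2,5-dimethoxy-3-methylphenyl)-4-methylhex-4-enoate
Conditions: N-hydroxyphthalimide, N,N'-diisopropylcarbodiimide, DMAP (cat.), CH2Cl2, rt
Reagents that add atoms: N-hydroxyphthalimide O=C1c2ccccc2C(=O)N1O
Why: Carbodiimide esterification should give the redox-active ester, whose carboxyl carbon is the temporary activating group lost as CO2 in step 17.

Step 17
Reactants: 14 (5R,6E,10E)-6-(hydroxymethyl)-11-iodo-2,10-dimethylundeca-2,6,10-trien-5-ol; 26 1,3-dioxo-1,3-dihydro-2H-isoindol-2-yl (4E)-6-(2,5-dimethoxy-3-methylphenyl)-4-methylhex-4-enoate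
Product: 27 (5R,6E,10E,14E)-16-(2,5-dimethoxy-3-methylphenyl)-6-(hydroxymethyl)-2,10,14-trimethylhexadeca-2,6,10,14-tetraen-5-ol
Conditions: 14 (1.0 equiv), 26 (1.8 equiv), NiCl2·6H2O (10 mol %), 2,2'-bipyridine (10 mol %), AgNO3 (0.3 equiv), LiCl, DMF, Mg anode, reticulated vitreous carbon cathode, constant current, rt, undivided cell
Reagents that add atoms: none
Why: Cathodic reduction should give low-valent nickel–bipyridine, which adds to the C–I bond of 14 with retention to give a divalent alkenylnickel iodide, while one-electron reduction of 26 (by low-valent nickel or at the silver-coated cathode) releases CO2 and phthalimide anion and leaves the primary C5' radical; capture of this radical and reductive elimination from trivalent nickel form the C5'–C6' bond, the magnesium anode supplying the two electrons. The closest known reaction type is the nickel-catalysed reductive (cross-electrophile) decarboxylative alkenylation of N-acyloxyphthalimides with alkenyl halides, which is established for homoallylic terpenoid active esters and 2-methylalk-1-enyl iodides. No ring is closed and no stereocentre is created; the C12' centre is remote and untouched. Cross-coupling over homo-coupling is secured by the different activation modes of the two electrophiles (two-electron oxidative addition for the sp2 iodide, one-electron fragmentation for the ester) and by the excess of 26. The E geometry at C6'=C7' is kept because oxidative addition and reductive elimination at nickel are stereoretentive at sp2 carbon, and C2'=C3' is kept because the C5' radical is homoallylic, insulated by C4', cannot delocalise, and is held away from the arene by the E alkene so that no 5- or 6-membered cyclisation is open. Free hydroxyl groups and the dimethoxyarene are not reduced at the potential of the nickel couple, so the diol needs no protecting group.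

Step 18
Reactants: 27 (5R,6E,10E,14E)-16-(2,5-dimethoxy-3-methylphenyl)-6-(hydroxymethyl)-2,10,14-trimethylhexadeca-2,6,10,14-tetraen-5-ol
Product: 28 2-[(2E,6E,10E,12R)-12-hydroxy-11-(hydroxymethyl)-3,7,15-trimethylhexadeca-2,6,10,14-tetraen-1-yl]-6-methylcyclohexa-2,5-diene-1,4-dione
Conditions: (NH4)2Ce(NO3)6 (2.5 equiv), MeCN/H2O, 0 °C, short reaction time
Reagents that add atoms: water O
Why: Oxidative demethylation of the 1,4-dimethoxyarene by tetravalent cerium (arene radical cation, attack of water, loss of two methanol) should unmask the quinone much faster than the isolated trisubstituted alkenes or the allylic 1,3-diol are attacked.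

**Compound list**

1 | hexa-1,5-diyne | C#CCCC#C | starting material
2 | lithium hexa-1,5-diyn-1-ide | [Li]C#CCCC#C | intermediate
3 | trimethyl(hexa-1,5-diyn-1-yl)silane | C[Si](C)(C)C#CCCC#C | intermediate
4 | 4-methylpent-3-enoic acid | CC(C)=CCC(=O)O | starting material
5 | N-methoxy-N,4-dimethylpent-3-enamide | CC(C)=CCC(=O)N(C)OC | intermediate
6 | lithium 6-(trimethylsilyl)hexa-1,5-diyn-1-ide | [Li]C#CCCC#C[Si](C)(C)C | intermediate
7 | 2-methyl-11-(trimethylsilyl)undec-2-ene-6,10-diyn-5-one | CC(C)=CCC(=O)C#CCCC#C[Si](C)(C)C | intermediate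
8 | (5R)-2-methyl-11-(trimethylsilyl)undec-2-ene-6,10-diyn-5-ol | CC(C)=CC[C@@H](O)C#CCCC#C[Si](C)(C)C | intermediate
9 | (5R,6Z)-2-methyl-6-(tributylstannyl)-11-(trimethylsilyl)undeca-2,6-dien-10-yn-5-ol | CC(C)=CC[C@@H](O)/C(=C/CCC#C[Si](C)(C)C)[Sn](CCCC)(CCCC)CCCC | intermediate
10 | methyl (2Z)-2-[(1R)-1-hydroxy-4-methylpent-3-en-1-yl]-7-(trimethylsilyl)hept-2-en-6-ynoate | CC(C)=CC[C@@H](O)/C(=C/CCC#C[Si](C)(C)C)C(=O)OC | intermediate
11 | (5R,6E)-6-(hydroxymethyl)-2-methyl-11-(trimethylsilyl)undeca-2,6-dien-10-yn-5-ol | CC(C)=CC[C@@H](O)/C(=C/CCC#C[Si](C)(C)C)CO | intermediate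
12 | (5R,6E)-6-(hydroxymethyl)-2-methylundeca-2,6-dien-10-yn-5-ol | CC(C)=CC[C@@H](O)/C(=C/CCC#C)CO | intermediate
13 | bis(dimethylaluminium) alkoxide of the (E)-alkenyldimethylalane from 12 | CC(C)=CC[C@@H](O[Al](C)C)/C(=C/CC/C(C)=C/[Al](C)C)CO[Al](C)C | intermediate
14 | (5R,6E,10E)-6-(hydroxymethyl)-11-iodo-2,10-dimethylundeca-2,6,10-trien-5-ol | CC(C)=CC[C@@H](O)/C(=C/CC/C(C)=C/I)CO | intermediate
15 | 4-methoxy-2-methylphenol | Cc1cc(OC)ccc1O | starting material
16 | 2-bromo-4-methoxy-6-methylphenol | Cc1cc(OC)cc(Br)c1O | intermediate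
17 | 1-bromo-2,5-dimethoxy-3-methylbenzene | COc1cc(C)c(OC)c(Br)c1 | intermediate
18 | geranyl bromide, (2E)-1-bromo-3,7-dimethylocta-2,6-diene | CC(C)=CCC/C(C)=C/CBr | starting material
19 | (2,5-dimethoxy-3-methylphenyl)lithium | COc1cc(C)c(OC)c([Li])c1 | intermediate
20 | (2,5-dimethoxy-3-methylphenyl)copper | COc1cc(C)c(OC)c([Cu])c1 | intermediate
21 | 1-[(2E)-3,7-dimethylocta-2,6-dien-1-yl]-2,5-dimethoxy-3-methylbenzene | COc1cc(C)c(OC)c(C/C=C(\C)CCC=C(C)C)c1 | intermediate
22 | (6E)-3-bromo-8-(2,5-dimethoxy-3-methylphenyl)-2,6-dimethyloct-6-en-2-ol (racemic) | COc1cc(C)c(OC)c(C/C=C(\C)CCC(Br)C(C)(C)O)c1 | intermediate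
23 | 3-[(3E)-5-(2,5-dimethoxy-3-methylphenyl)-3-methylpent-3-en-1-yl]-2,2-dimethyloxirane (racemic) | COc1cc(C)c(OC)c(C/C=C(\C)CCC2OC2(C)C)c1 | intermediate
24 | (4E)-6-(2,5-dimethoxy-3-methylphenyl)-4-methylhex-4-enal | COc1cc(C)c(OC)c(C/C=C(\C)CCC=O)c1 | intermediate
25 | (4E)-6-(2,5-dimethoxy-3-methylphenyl)-4-methylhex-4-enoic acid | COc1cc(C)c(OC)c(C/C=C(\C)CCC(=O)O)c1 | intermediate
26 | 1,3-dioxo-1,3-dihydro-2H-isoindol-2-yl (4E)-6-(2,5-dimethoxy-3-methylphenyl)-4-methylhex-4-enoate | COc1cc(C)c(OC)c(C/C=C(\C)CCC(=O)ON2C(=O)c3ccccc3C2=O)c1 | intermediate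
27 | (5R,6E,10E,14E)-16-(2,5-dimethoxy-3-methylphenyl)-6-(hydroxymethyl)-2,10,14-trimethylhexadeca-2,6,10,14-tetraen-5-ol | CC(C)=CC[C@@H](O)/C(=C/CC/C(C)=C/CC/C(C)=C/Cc1cc(OC)cc(C)c1OC)CO | intermediate
28 | 2-[(2E,6E,10E,12R)-12-hydroxy-11-(hydroxymethyl)-3,7,15-trimethylhexadeca-2,6,10,14-tetraen-1-yl]-6-methylcyclohexa-2,5-diene-1,4-dione | CC(C)=CC[C@@H](O)/C(=C/CC/C(C)=C/CC/C(C)=C/CC1=CC(=O)C=C(C)C1=O)CO | target

**Totals and risks**

Total step count: 18. Longest linear sequence: 10 steps (steps 1, 3 to 9, 17, 18).

Step 17. The two electrophiles may be consumed separately (reductive dimerisation of the vinyl iodide, reduction or dimerisation of the C5' radical), or the free diol may be acylated by the active ester before coupling. The fallback replaces the radical union by a two-electron Suzuki–Miyaura coupling; it sets out from 26 and comes back at 27. Copper-catalysed decarboxylative borylation of 26 (B2pin2, Cu(acac)2, LiOH·H2O, MgCl2, dioxane/DMF, rt) should give 2-[(3E)-5-(2,5-dimethoxy-3-methylphenyl)-3-methylpent-3-en-1-yl]-4,4,5,5-tetramethyl-1,3,2-dioxaborolane F1. Treatment with KHF2 in MeOH/H2O should give potassium [(3E)-5-(2,5-dimethoxy-3-methylphenyl)-3-methylpent-3-en-1-yl]trifluoroborate F2. Coupling of F2 with 14 (PdCl2(dppf), Cs2CO3, toluene/H2O, 80 °C) should then give 27 with retention of the vinyl geometry.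

Step 9. The aluminium alkoxides formed from the free 1,3-diol may slow or divert the methylalumination, and during iodinolysis iodine may add to the electron-rich alkenes with participation of a neighbouring oxygen. The fallback masks the diol through the organoaluminium and coupling steps; it sets out from 12 and comes back at 27. Silylation (t-BuMe2SiCl, imidazole, DMF) should give (5R,6E)-5-[(tert-butyldimethylsilyl)oxy]-6-{[(tert-butyldimethylsilyl)oxy]methyl}-2-methylundeca-2,6-dien-10-yne F3. Carboalumination as in step 9 should pass through the corresponding (E)-alkenyldimethylalane F4 (not isolated) and, after iodine, give the bis-silylated (E)-vinyl iodide F5. Coupling of F5 with 26 under the conditions of step 17 should give the bis-silyl ether of 27 F6, and Bu4NF in THF should release 27.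

Step 13. The bromonium source may attack the electron-rich dimethoxyarene or discriminate poorly between the two trisubstituted alkenes. The fallback installs the epoxide before the ring is attached; it sets out from 17 (through arylcopper 20, generated as in step 12) and comes back at 23. Geranyl acetate (commercial, CC(=O)OC/C=C(\C)CCC=C(C)C) is epoxidised at the remote alkene, the inner one being deactivated by the allylic acetate (mCPBA, CH2Cl2, −20 °C), to give (2E)-5-(3,3-dimethyloxiran-2-yl)-3-methylpent-2-en-1-yl acetate F7. Methanolysis (K2CO3, MeOH) should give (2E)-5-(3,3-dimethyloxiran-2-yl)-3-methylpent-2-en-1-ol F8, and CBr4/PPh3 (CH2Cl2, 0 °C) should give 3-[(3E)-5-bromo-3-methylpent-3-en-1-yl]-2,2-dimethyloxirane F9. Allylation of 20 with F9 (THF, −78 → 0 °C) should give 23 directly.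

**Further compounds**

F1 | step 17 | 2-[(3E)-5-(2,5-dimethoxy-3-methylphenyl)-3-methylpent-3-en-1-yl]-4,4,5,5-tetramethyl-1,3,2-dioxaborolane | COc1cc(C)c(OC)c(C/C=C(\C)CCB2OC(C)(C)C(C)(C)O2)c1
F2 | step 17 | potassium [(3E)-5-(2,5-dimethoxy-3-methylphenyl)-3-methylpent-3-en-1-yl]trifluoroborate | COc1cc(C)c(OC)c(C/C=C(\C)CC[B-](F)(F)F)c1.[K+]
F3 | step 9 | (5R,6E)-5-[(tert-butyldimethylsilyl)oxy]-6-{[(tert-butyldimethylsilyl)oxy]methyl}-2-methylundeca-2,6-dien-10-yne | CC(C)=CC[C@@H](O[Si](C)(C)C(C)(C)C)/C(=C/CCC#C)CO[Si](C)(C)C(C)(C)C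
F4 | step 9 | (E)-alkenyldimethylalane from F3 (not isolated) | CC(C)=CC[C@@H](O[Si](C)(C)C(C)(C)C)/C(=C/CC/C(C)=C/[Al](C)C)CO[Si](C)(C)C(C)(C)C
F5 | step 9 | (5R,6E,10E)-5-[(tert-butyldimethylsilyl)oxy]-6-{[(tert-butyldimethylsilyl)oxy]methyl}-11-iodo-2,10-dimethylundeca-2,6,10-triene | CC(C)=CC[C@@H](O[Si](C)(C)C(C)(C)C)/C(=C/CC/C(C)=C/I)CO[Si](C)(C)C(C)(C)C
F6 | step 9 | bis(tert-butyldimethylsilyl) ether of 27 | CC(C)=CC[C@@H](O[Si](C)(C)C(C)(C)C)/C(=C/CC/C(C)=C/CC/C(C)=C/Cc1cc(OC)cc(C)c1OC)CO[Si](C)(C)C(C)(C)C
F7 | step 13 | (2E)-5-(3,3-dimethyloxiran-2-yl)-3-methylpent-2-en-1-yl acetate (racemic) | CC(=O)OC/C=C(\C)CCC1OC1(C)C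
F8 | step 13 | (2E)-5-(3,3-dimethyloxiran-2-yl)-3-methylpent-2-en-1-ol (racemic) | OC/C=C(\C)CCC1OC1(C)C
F9 | step 13 | 3-[(3E)-5-bromo-3-methylpent-3-en-1-yl]-2,2-dimethyloxirane (racemic) | BrC/C=C(\C)CCC1OC1(C)C
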